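**Plan**

The target is a tricoumarin: coumarin A is bonded through C6 to C8 of 7-hydroxycoumarin B and through O7 to C3 of 7-hydroxycoumarin C.
Retrosynthesis first cuts ring C at O1–C2 and C3=C4, leaving 2,4-dihydroxybenzaldehyde and an eight-membered aryl lactone O7(A)–CH2–C(=O)–O7(B). It then cuts the C6(A)–C8(B) biaryl bond, the ester C(=O)–O7(B) and the ether O7(A)–CH2.
Enabling feature: O7 of ring A and O7 of ring B both sit ortho to the C6(A)–C8(B) bond, and O7(A) must carry the two carbons that become C3 and C2 of ring C. An O–CH2–C(=O)–O bridge can therefore hold C6(A)–Br and C8(B)–I together for an intramolecular coupling.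
Forward order: ring B is bought and iodinated at C8; ring A is built by Pechmann condensation with bromine in place; then ether, ester, the temporary eight-membered ring (key step), and finally ring C from the bridge.
Stereochemistry: the target has no stereocentre and its biaryl axis carries no descriptor, so nothing has to be set.

Key step: step 6

Assumption: the C6(A)–C8(B) axis, flanked by three ortho oxygens and drawn without a descriptor, is treated as configurationally undefined, so no atroposelective measure is planned.

**Route**

Step 1
Reactants: 1 umbelliferone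
Product: 2 7-hydroxy-8-iodo-2H-chromen-2-one
Conditions: I2 (1.0 equiv), KI, 20% aq NH3, rt; then dilute H2SO4
Reagents that add atoms: iodine, II
Why: Electrophilic aromatic iodination of the 7-phenoxide goes to C8, the ortho position lying between O1 and O7, which is the established site for 7-hydroxycoumarins under I2/KI/NH3 when iodine is limited to one equivalent.

Step 2
Reactants: 3 4-bromoresorcinol; 4 DL-malic acid
Product: 6 6-bromo-7-hydroxy-2H-chromen-2-one, via 3-oxopropanoic acid 5 (not isolated)
Conditions: conc. H2SO4, 110 °C; poured onto ice
Reagents that add atoms: none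
Why: von Pechmann condensation, in which malic acid loses CO and water to give formylacetic acid 5, which attacks the only open activated carbon of 3 (ortho to one OH, para to the other) and lactonises, placing bromine at C6 and the free hydroxyl at C7.

Step 3
Reactants: 6 6-bromo-7-hydroxy-2H-chromen-2-one; 7 tert-butyl bromoacetate
Product: 8 tert-butyl 2-[(6-bromo-2-oxo-2H-chromen-7-yl)oxy]acetate
Conditions: K2CO3, acetone, reflux
Reagents that add atoms: none
Why: Williamson ether synthesis, in which the single acidic phenol is alkylated by the reactive alpha-bromo ester under mild carbonate conditions that leave the lactone and the tert-butyl ester untouched.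

Step 4
Reactants: 8 tert-butyl 2-[(6-bromo-2-oxo-2H-chromen-7-yl)oxy]acetate
Product: 9 2-[(6-bromo-2-oxo-2H-chromen-7-yl)oxy]acetic acid
Conditions: TFA/CH2Cl2 (1:2), rt
Reagents that add atoms: none
Why: Acidolysis of the tert-butyl ester with loss of isobutene frees the carboxylic acid without base, so the coumarin lactone and the aryl bromide are not touched.

Step 5
Reactants: 9 2-[(6-bromo-2-oxo-2H-chromen-7-yl)oxy]acetic acid; 2 7-hydroxy-8-iodo-2H-chromen-2-one
Product: 10 8-iodo-2-oxo-2H-chromen-7-yl 2-[(6-bromo-2-oxo-2H-chromen-7-yl)oxy]acetate
Conditions: DCC, DMAP (0.1 equiv), CH2Cl2/DMF, 0 °C to rt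
Reagents that add atoms: none
Why: Steglich esterification, in which the O-acylisourea is relayed by DMAP to an acylpyridinium ion that acylates the mono-ortho-substituted iodophenol under neutral conditions, giving the aryl ester that ties ring A to ring B.

Step 6
Reactants: 10 8-iodo-2-oxo-2H-chromen-7-yl 2-[(6-bromo-2-oxo-2H-chromen-7-yl)oxy]acetate
Product: 12 oxyacetate-bridged 6,8'-bicoumarin eight-membered lactone, via aryl trimethylstannane 11 (not isolated)
Conditions: PdCl2(PPh3)2 (10 mol %), (Me3Sn)2 (1.1 equiv), degassed 1,4-dioxane (0.005 M), 100 °C, Ar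
Reagents that add atoms: hexamethylditin, C[Sn](C)(C)[Sn](C)(C)C (atoms kept only in intermediate 11; none in 12)
Why: Stille–Kelly coupling: the ditin reduces PdCl2(PPh3)2 to zerovalent palladium, which adds first to the weaker C8–I bond of ring B, and exchange with (Me3Sn)2 turns this site into aryl stannane 11. The catalyst then adds to C6–Br of ring A, the tin group is handed over within the same molecule, and reductive elimination forges the C6(A)–C8(B) bond. The closest known reaction type is the palladium/hexaalkylditin-mediated ring-forming coupling of two tethered aryl halides, with Ullmann couplings across ester tethers as a second analogy. The eight-membered dioxocinone ring closes by aryl–aryl reductive elimination from a nine-membered diarylpalladium cycle, helped by the O–CH2–C(=O)–O bridge linking two oxygens that both stand ortho to the new bond. No stereocentre arises and the new axis is left uncontrolled. The step needs iodide-before-bromide chemoselectivity (two different halogens, barely more than one equivalent of ditin), the correct site (fixed by where the halogens sit) and ring closure over oligomerisation (short tether, high dilution), while the base-free medium leaves the aryl ester and both coumarin lactones intact.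

Step 7
Reactants: 12 oxyacetate-bridged 6,8'-bicoumarin eight-membered lactone; 13 2,4-dihydroxybenzaldehyde
Product: 15 7-hydroxy-8-{7-[(7-hydroxy-2-oxo-2H-chromen-3-yl)oxy]-2-oxo-2H-chromen-6-yl}-2H-chromen-2-one (target), via 2-formyl-5-hydroxyphenyl ester 14 (not isolated)
Conditions: 13 (1.5 equiv), DBU (3 equiv), 4 Å molecular sieves, MeCN, rt then 60 °C; 1 M HCl work-up
Reagents that add atoms: none
Why: Proposed new method: DBU generates the phenoxides of 13, and the 2-phenoxide attacks the strained, electron-poor aryl ester of the eight-membered lactone (aryl ester transesterification, the B-ring 7-phenoxide being a good leaving group) to give the 2-formylaryl aryloxyacetate 14, whose activated CH2 then adds to the neighbouring aldehyde and loses water (intramolecular Knoevenagel, six-membered ring closure), turning the bridge CH2 and C=O into C3 and C2 of ring C and releasing the 7-OH of ring B; acylation at the 4-OH of 13 or return to 12 is reversible and is drained by the irreversible coumarin-forming condensation, and a Knoevenagel-first then translactonisation order leads to the same product; the closest known reaction types are base-mediated acyl transfer between aryl esters and the O-acylation/intramolecular Knoevenagel synthesis of 3-aryloxycoumarins from salicylaldehydes and activated aryloxyacetic acid derivatives (acid chlorides, Perkin-type mixed anhydrides).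

**Compound list**

1 | umbelliferone (7-hydroxy-2H-chromen-2-one) | O=c1ccc2ccc(O)cc2o1 | starting material
2 | 7-hydroxy-8-iodo-2H-chromen-2-one | O=c1ccc2ccc(O)c(I)c2o1 | intermediate
3 | 4-bromoresorcinol (4-bromobenzene-1,3-diol) | Oc1ccc(Br)c(O)c1 | starting material
4 | DL-malic acid (racemic 2-hydroxybutanedioic acid) | OC(=O)CC(O)C(=O)O | starting material
5 | 3-oxopropanoic acid (formylacetic acid) | O=CCC(=O)O | intermediate (not isolated)
6 | 6-bromo-7-hydroxy-2H-chromen-2-one | O=c1ccc2cc(Br)c(O)cc2o1 | intermediate
7 | tert-butyl bromoacetate | CC(C)(C)OC(=O)CBr | starting material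
8 | tert-butyl 2-[(6-bromo-2-oxo-2H-chromen-7-yl)oxy]acetate | CC(C)(C)OC(=O)COc1cc2oc(=O)ccc2cc1Br | intermediate
9 | 2-[(6-bromo-2-oxo-2H-chromen-7-yl)oxy]acetic acid | OC(=O)COc1cc2oc(=O)ccc2cc1Br | intermediate
10 | 8-iodo-2-oxo-2H-chromen-7-yl 2-[(6-bromo-2-oxo-2H-chromen-7-yl)oxy]acetate | O=C(COc1cc2oc(=O)ccc2cc1Br)Oc1ccc2ccc(=O)oc2c1I | intermediate
11 | 2-oxo-8-(trimethylstannyl)-2H-chromen-7-yl 2-[(6-bromo-2-oxo-2H-chromen-7-yl)oxy]acetate | O=C(COc1cc2oc(=O)ccc2cc1Br)Oc1ccc2ccc(=O)oc2c1[Sn](C)(C)C | intermediate (not isolated)
12 | eight-membered lactone in which O7 of coumarin A and O7 of coumarin B are bridged by CH2–C(=O) and C6 of A is bonded to C8 of B | O=C1COc2cc3oc(=O)ccc3cc2-c2c(O1)ccc1ccc(=O)oc21 | intermediate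
13 | 2,4-dihydroxybenzaldehyde | O=Cc1ccc(O)cc1O | starting material
14 | 2-formyl-5-hydroxyphenyl 2-{[6-(7-hydroxy-2-oxo-2H-chromen-8-yl)-2-oxo-2H-chromen-7-yl]oxy}acetate | O=Cc1ccc(O)cc1OC(=O)COc1cc2oc(=O)ccc2cc1-c1c(O)ccc2ccc(=O)oc12 | intermediate (not isolated)
15 | 7-hydroxy-8-{7-[(7-hydroxy-2-oxo-2H-chromen-3-yl)oxy]-2-oxo-2H-chromen-6-yl}-2H-chromen-2-one (CNP0215289.0) | O=c1ccc2cc(-c3c(O)ccc4ccc(=O)oc34)c(Oc3cc4ccc(O)cc4oc3=O)cc2o1 | target

**Step count**

Total steps: 7.
Longest linear sequence: 6 steps (3 → 6 → 8 → 9 → 10 → 12 → 15, steps 2 to 7). Step 1 supplies 2 for the convergent esterification in step 5.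

**Steps most likely to fail**

1. Step 7 (proposed new method). Acyl transfer may stall at the unproductive 4-O-acylated aldehyde, or water released by the condensation may hydrolyse the lactone before the Knoevenagel closure takes place. The fallback uses known chemistry, sets out from 12 and returns at 15. The strained aryl ester of 12 would be saponified with LiOH in aqueous THF at 0 °C and acidified to give the hydroxy acid F1. Perkin–Oglialoro condensation of F1 with 13 in Ac2O/Et3N at 110 °C should close ring C and acetylate both phenols, giving the diacetate F2. Methanolysis with K2CO3 in MeOH at 0 °C and acidification would then deliver 15.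

2. Step 6. Closure of the eight-membered ring may be slower than protodestannylation, double stannylation or intermolecular coupling, so that the biaryl bond forms between molecules or not at all. The fallback gives up the tether, makes the same C6(A)–C8(B) bond intermolecularly, sets out from 8 (with 2) and returns at 15. Miyaura borylation of 8 (B2pin2, PdCl2(dppf), KOAc, dioxane, 85 °C) should give the pinacol boronate F3. Suzuki–Miyaura coupling of F3 with iodophenol 2 (Pd(OAc)2, SPhos, K3PO4, toluene/water, 80 °C) would give the biaryl tert-butyl ester F4. TFA in CH2Cl2 then frees the hydroxy acid F1, which proceeds through the Perkin condensation to the diacetate F2 and by methanolysis to 15, as described under point 1.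

3. Step 2. Sulfonation, charring and acid-promoted loss or migration of bromine in hot H2SO4 may erode the yield or give regioisomeric bromocoumarins. The fallback builds the lactone onto a preformed bromo-salicylaldehyde, sets out from 13 and returns at 6. Bromination of 13 with Br2 in AcOH should give 5-bromo-2,4-dihydroxybenzaldehyde F5, the position para to the 2-OH and ortho to the 4-OH being the most activated one. Wittig olefination of F5 with ethyl (triphenylphosphoranylidene)acetate in refluxing N,N-diethylaniline would form ethyl (E)-3-(5-bromo-2,4-dihydroxyphenyl)prop-2-enoate F6 (not isolated), which isomerises thermally and lactonises to 6.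

**Further compounds**

F1 | step 7 | 2-{[6-(7-hydroxy-2-oxo-2H-chromen-8-yl)-2-oxo-2H-chromen-7-yl]oxy}acetic acid | OC(=O)COc1cc2oc(=O)ccc2cc1-c1c(O)ccc2ccc(=O)oc12
F2 | step 7 | diacetate of 15 (acetates on the 7-OH of ring B and the 7-OH of ring C) | CC(=O)Oc1ccc2cc(Oc3cc4oc(=O)ccc4cc3-c3c(OC(C)=O)ccc4ccc(=O)oc34)c(=O)oc2c1
F3 | step 6 | tert-butyl 2-{[2-oxo-6-(4,4,5,5-tetramethyl-1,3,2-dioxaborolan-2-yl)-2H-chromen-7-yl]oxy}acetate | CC(C)(C)OC(=O)COc1cc2oc(=O)ccc2cc1B1OC(C)(C)C(C)(C)O1
F4 | step 6 | tert-butyl 2-{[6-(7-hydroxy-2-oxo-2H-chromen-8-yl)-2-oxo-2H-chromen-7-yl]oxy}acetate | CC(C)(C)OC(=O)COc1cc2oc(=O)ccc2cc1-c1c(O)ccc2ccc(=O)oc12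
F5 | step 2 | 5-bromo-2,4-dihydroxybenzaldehyde | O=Cc1cc(Br)c(O)cc1O
F6 | step 2 | ethyl (E)-3-(5-bromo-2,4-dihydroxyphenyl)prop-2-enoate | CCOC(=O)/C=C/c1cc(Br)c(O)cc1O
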